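# Proposed synthesis of 5-O-methyl-8-prenylafzelechin-4β-ol by an oxocarbenium ortho-quinone methide cycloaddition with a styrenyl boronate

## Analysis of the target

The target 23 is a flavan-3,4-diol: a chroman (ring C fused to ring A) with a 4-hydroxyphenyl group (ring B) at C2 and hydroxyls at C3 and C4. Ring A is fully differentiated, with OMe at C5, OH at C7 and a prenyl group at C8; only C6 is unsubstituted. The three contiguous stereocentres are C2 (R), C3 (S) and C4 (S). The aryl group at C2 and the 3-OH are trans and both equatorial on the half-chair, while the 3-OH and 4-OH are cis, so the 4-OH is pseudoaxial and trans to the aryl group. This 3,4-cis arrangement is the one that neither a small hydride on a 4-ketone nor capture of a C4 cation by an outside nucleophile delivers; both prefer 3,4-trans.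

The molecule is fragile in several ways. The C4–OH is benzylic to a 2,4,6-trioxygenated ring and ionises with traces of acid. A free 7-phenoxide is para to C4a and can expel a leaving group from C4 as a para-quinone methide. The prenyl alkene cyclises onto a neighbouring phenol in strong acid and rules out hydrogenolysis, osmylation and peracids anywhere on the skeleton.

The difficulty is therefore to set C2 and C3 in absolute terms and C4 relative to them with the prenyl group present, and to place OMe, OH and prenyl correctly on ring A. The strategy rests on the two bonds that bound ring C, O1–C2 and C3–C4. They join C4, a carbon already attached to ring A at the oxidation level of a salicylaldehyde, to the two-carbon unit C2–C3 of a ring B styrene. An E alkene encodes the 2,3-trans relationship, and boron at C3 stands in for the oxygen.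

## Retrosynthetic reasoning

**Phenol deprotection last.** Target 23 is traced to its bis-silyl ether 22 by cutting the two aryl O–Si bonds. While C4 carries any leaving group, a free 7-phenol is a liability, so the phenols stay masked until the diol is in place. Triisopropylsilyl ethers are chosen over tert-butyldimethylsilyl ethers because they must outlast a basic oxidation and a carbonate methanolysis. The forward step has to be buffered so that no phenoxide and no strong acid meets the benzylic C4–OH.

**C4–O through a tether.** Diol 22 is traced to the cis-fused cyclic carbonate 21, and 21 to the tert-butyl carbonate 19 by cutting the C4–O bond. The cut is made here because C4 ionises easily, so its configuration in 19 does not matter, and a five-membered carbonate spanning C3 and C4 can only be cis. What is gained is the 3,4-cis relationship that intermolecular chemistry does not give. The forward reaction must ionise the C4–OMe bond and let the carbonyl oxygen on C3 close onto the cation through ion 20.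

**C3–O from C3–B.** Carbonate 19 comes from alcohol 18, and 18 from boronate 17 by exchanging the C3–O bond for a C3–B bond. Oxidation of a C–B bond proceeds with retention, so the configuration set at C3 in the ring-forming step carries over unchanged.

**Ring C by cycloaddition.** Boronate 17 is cut at O1–C2 and C3–C4 into aldehyde 9, styrenyl boronate 13 and orthoformate 14, by way of acetal 15 and oxocarbenium ion 16. These are the only two bonds whose cleavage gives two simple, separately made aromatic pieces and leaves C4 oxygenated. The E geometry of 13 becomes the 2,3-trans relationship. Boron is used as the placeholder at C3 because it leaves the polarity of the styrene intact. An oxygen substituent directly on the alkene would reverse that polarity and join the aryl-bearing carbon to C4. The forward reaction has to form both bonds, keep the boron, and choose one face under the control of a chiral Brønsted acid.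

**Ring A aldehyde.** Aldehyde 9 is traced through diol 8 and bis-MOM aldehyde 7 to the symmetrical prenyl arene 5, then to bis-MOM ether 2 and on to 5-methoxyresorcinol 1 and prenyl bromide 3. The C–CHO and C–prenyl bonds are cut because both can be made by directed ortho-metalation (via aryllithiums 6 and 4). Because 5 is symmetrical, the formylation can give only one aldehyde, which fixes OMe at the future C5 and prenyl at the future C8.

**Ring B boronate.** Boronate 13 is cut at the C–B bond to alkyne 11 and pinacolborane 12; 11 is the silyl ether of 4-ethynylphenol 10. Syn hydroboration of the terminal alkyne gives the E isomer only.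

## Alternatives that were turned down

**Alternative 1: aryne insertion into a carboxylic acid.** The disconnection cuts C4a–C4 and C8a–O1. It leads to an aryne of ring A, released from silyl triflate A2, and to the acetonide acid A3, which carries C2, C3 and C4. In the forward step CsF generates the aryne; the carboxylate adds through oxygen at C8a, and the aryl anion then takes over the acyl group at C4a, giving the ortho-hydroxyaryl ketone A1.

- In its favour: both stereocentres come from a dependable asymmetric dihydroxylation of a cinnamate, which is a sounder source of absolute configuration than an untested asymmetric cycloaddition. C4 arrives as a ketone, and the methoxy group next to the aryne polarises it in the required sense.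
- Against it: A2 is a hexasubstituted benzene needing its own long sequence. The prenyl-bearing carbon flanks the site of oxygen attack and opposes the electronic bias, and the prenyl alkene can undergo an ene reaction with the aryne.
- The key step closes no ring. A1 still needs closure at the para-oxygenated benzylic C2 with clean inversion, a 3,4-cis-selective reduction, and removal of MOM ethers before the acid-labile diol exists.
- Comparison: the chosen route forms ring C and two skeletal bonds in one step from two short arms, and needs roughly half the operations.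

**Alternative 2: tethered C4–H oxidation of a flavan-3-ol.** Only the C4–O bond is cut; the flavan-3-ol skeleton is assumed to be built already. DDQ abstracts hydride from C4 of the tert-butyl carbonate A5 and the carbonyl oxygen captures the cation, giving the cis-fused carbonate A4. A bromine at C8 holds the place of the prenyl group.

- In its favour: DDQ oxidation at C4 of protected flavan-3-ols is established chemistry, so on this point the alternative is stronger than the chosen key step. The tether gives 3,4-cis for the same reason as in the chosen route.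
- Against it: the prenyl group cannot be present during the oxidation, which is why the bromide is needed. It must then be introduced late, in a molecule that holds a base-labile carbonate and an ionisable C4–O bond. Halogen–lithium exchange is excluded, and a cross-coupling (for example Pd(PPh3)4 with a prenylboronate) raises linear-versus-branched selectivity.
- A5 itself requires a full asymmetric flavan-3-ol synthesis, with the 5-OMe/7-O differentiation and a C8-selective bromination, before the key step can be tried.
- Comparison: the chosen route uses the same tether but reaches the C4-oxygenated skeleton directly, with the prenyl group in place from the start.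

**Alternative 3: ring A by Diels–Alder aromatisation on ring C.** The disconnection cuts C4a–C5 and C8–C8a, so ring A is built last on a preformed chiral ring C. Diene A8 adds across the sulfinyl enone of dihydropyranone A7. Loss of benzenesulfenic acid, methanol and the silyl group then gives dihydroflavonol A6.

- In its favour: the whole substitution pattern of ring A is fixed by the polarity of the diene, C4 arrives as a ketone, and the 7-OH emerges free. On ring A regiochemistry it is at least as secure as two directed metalations.
- Against it: A8 is a hydrolytically fragile ketene-acetal diene with a substituted, hindered terminus. A7 has an epimerisable C3 and can open by β-elimination of O1 during thermal aromatisation. Both partners are multistep.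
- After the key step a 3,4-cis-selective reduction of the ketone is still owed, and small hydrides give trans.
- Comparison: the alternative spends its key step on the achiral aromatic ring. The chosen strategy buys ring A cheaply and spends its key step on ring C and its stereocentres.

Key step: step 8

## Route

The enantiomer of the phosphoric acid that delivers the (2S,3S) boronate 17 is fixed in a first screen and the route is written for it; the sense of induction cannot be derived with confidence.

Step 1
Reactants: 1 5-methoxyresorcinol
Product: 2 1-methoxy-3,5-bis(methoxymethoxy)benzene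
Conditions: MOMCl (2.5 equiv), i-Pr2NEt (3 equiv), CH2Cl2, 0 °C to rt
Reagents that add atoms: chloromethyl methyl ether (MOMCl), COCCl
Why: O-alkylation of both phenols; the MOM ethers protect the phenols and act as the directing groups for the two metalations that follow.

Step 2
Reactants: 2 1-methoxy-3,5-bis(methoxymethoxy)benzene; 3 1-bromo-3-methylbut-2-ene (prenyl bromide)
Product: 5 5-methoxy-1,3-bis(methoxymethoxy)-2-(3-methylbut-2-enyl)benzene, via aryllithium 4 (not isolated)
Conditions: n-BuLi (1.1 equiv), TMEDA, THF, 0 °C; then CuBr·SMe2 (10 mol%), 3, −78 °C to rt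
Reagents that add atoms: none
Why: Directed ortho-metalation at the C–H between the two MOM ethers, the most acidic and best chelated site (two acetal oxygens against one acetal and one methyl ether elsewhere), then copper-catalysed allylation of aryllithium 4 at the primary carbon of 3. The product is symmetrical, which distinguishes it at once from the unsymmetrical regioisomer.

Step 3
Reactants: 5 5-methoxy-1,3-bis(methoxymethoxy)-2-(3-methylbut-2-enyl)benzene
Product: 7 6-methoxy-2,4-bis(methoxymethoxy)-3-(3-methylbut-2-enyl)benzaldehyde, via aryllithium 6 (not isolated)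
Conditions: n-BuLi (1.2 equiv), TMEDA, THF, −40 to 0 °C; then DMF, −78 °C to rt; H2O
Reagents that add atoms: N,N-dimethylformamide (DMF), CN(C)C=O
Why: Second directed ortho-metalation at one of the two equivalent ring positions flanked by a MOM ether and the methyl ether, then formylation with DMF. Because 5 is symmetrical, only one aldehyde can form.

Step 4
Reactants: 7 6-methoxy-2,4-bis(methoxymethoxy)-3-(3-methylbut-2-enyl)benzaldehyde
Product: 8 2,4-dihydroxy-6-methoxy-3-(3-methylbut-2-enyl)benzaldehyde
Conditions: HCl (3 M aq.), MeOH, rt to 40 °C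
Reagents that add atoms: none
Why: Acid-catalysed acetal exchange removes both MOM ethers, the one ortho to the aldehyde first. Dilute acid and low temperature are chosen so that the prenyl group does not cyclise onto the flanking phenols.

Step 5
Reactants: 8 2,4-dihydroxy-6-methoxy-3-(3-methylbut-2-enyl)benzaldehyde
Product: 9 2-hydroxy-6-methoxy-3-(3-methylbut-2-enyl)-4-(triisopropylsilyloxy)benzaldehyde
Conditions: TIPSCl (1.05 equiv), imidazole (2.2 equiv), DMF, 0 °C
Reagents that add atoms: chlorotriisopropylsilane (TIPSCl), CC(C)[Si](Cl)(C(C)C)C(C)C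
Why: Chemoselective silylation: the 2-OH is held in a hydrogen bond to the aldehyde and is the poorer nucleophile, so the more acidic para-hydroxyl reacts. Triisopropylsilyl is chosen over tert-butyldimethylsilyl so that the phenol ethers outlast the perborate oxidation and the carbonate methanolysis.

Step 6
Reactants: 10 4-ethynylphenol
Product: 11 (4-ethynylphenoxy)triisopropylsilane
Conditions: TIPSCl (1.1 equiv), imidazole (2.2 equiv), CH2Cl2, rt
Reagents that add atoms: chlorotriisopropylsilane (TIPSCl), CC(C)[Si](Cl)(C(C)C)C(C)C
Why: Silyl ether formation on the phenol, with the same group as on ring A so that one fluoride step frees both phenols at the end.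

Step 7
Reactants: 11 (4-ethynylphenoxy)triisopropylsilane; 12 pinacolborane
Product: 13 (E)-2-[4-(triisopropylsilyloxy)styryl]-4,4,5,5-tetramethyl-1,3,2-dioxaborolane
Conditions: 12 (1.2 equiv), Cp2Zr(H)Cl (5 mol%), Et3N (10 mol%), neat, 60 °C
Reagents that add atoms: none
Why: Cp2Zr(H)Cl-catalysed hydroboration of a terminal aryl alkyne: syn addition of H–B places boron on the terminal carbon and gives the E alkenyl boronate only.

Step 8
Reactants: 9 2-hydroxy-6-methoxy-3-(3-methylbut-2-enyl)-4-(triisopropylsilyloxy)benzaldehyde; 13 (E)-2-[4-(triisopropylsilyloxy)styryl]-4,4,5,5-tetramethyl-1,3,2-dioxaborolane; 14 trimethyl orthoformate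
Product: 17 (2S,3S,4S)-4,5-dimethoxy-8-(3-methylbut-2-enyl)-3-(4,4,5,5-tetramethyl-1,3,2-dioxaborolan-2-yl)-7-(triisopropylsilyloxy)-2-[4-(triisopropylsilyloxy)phenyl]chroman (2,3-trans; 2,4-cis), via dimethyl acetal 15 (not isolated), via oxocarbenium ion 16 (not isolated)
Conditions: TRIP [3,3'-bis(2,4,6-triisopropylphenyl)-1,1'-binaphthyl-2,2'-diyl hydrogen phosphate] (10 mol%, one enantiomer), 14 (2 equiv), 13 (2 equiv), 5 Å MS, toluene, −20 to 0 °C; Et3N quench, Et3N-deactivated silica
Reagents that add atoms: none
Why: Proposed new method: the acid and the orthoformate convert aldehyde 9 into acetal 15, whose ionisation gives the O-methyl oxocarbenium ion 16 (the protonated 4-methoxy ortho-quinone methide of ring A), held by the chiral phosphate through an ion pair and a hydrogen bond to the phenol. The boron-bearing alkene carbon of 13 is the nucleophilic end, because attack there leaves a cation that is benzylic to the para-silyloxyphenyl ring and hyperconjugated with the C–B bond; it bonds to C4, and the phenol oxygen then closes O1–C2 on that cation, so ring C forms by an asynchronous inverse-demand oxa-[4+2] cycloaddition, suprafacial on the alkene (in the stepwise limit a six-membered cation–phenol collapse). The closest known reactions are the acid-catalysed three-component union of salicylaldehydes, trimethyl orthoformate and styrenes to 2-aryl-4-methoxychromans and the chiral phosphoric acid catalysed [4+2] cycloadditions of ortho-quinone methides with styrenes; a boryl-substituted styrene has not been shown as the two-carbon partner. C2 and C3 are set relative to each other by suprafacial addition to the E alkene (2,3-trans, aryl and boron both equatorial) and in absolute terms by the phosphate, which shields one face of 16 and passes that choice on through the endo arrangement; C4 is set by the same face choice (2,4-cis expected) but is provisional. The step needs regioselectivity (secured by the para-oxygenated aryl group), retention of boron over alkenyl transfer (secured by the non-exchanging pinacol ester and the fast intramolecular oxygen capture), and preference for the styrene over the prenyl alkene (secured by its higher nucleophilicity and its excess). Any 2,4-trans epimer is separated here, because C4 is erased in step 11 and epimers of opposite C2/C3 sense would otherwise merge as enantiomers.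

Step 9
Reactants: 17 (2S,3S,4S)-4,5-dimethoxy-8-(3-methylbut-2-enyl)-3-(4,4,5,5-tetramethyl-1,3,2-dioxaborolan-2-yl)-7-(triisopropylsilyloxy)-2-[4-(triisopropylsilyloxy)phenyl]chroman
Product: 18 (2R,3S,4R)-4,5-dimethoxy-8-(3-methylbut-2-enyl)-7-(triisopropylsilyloxy)-2-[4-(triisopropylsilyloxy)phenyl]chroman-3-ol
Conditions: NaBO3·4H2O (4 equiv), THF/H2O (1:1), 0 °C to rt
Reagents that add atoms: sodium perborate, [Na+].[Na+].O[B-]1(O)OO[B-](O)(O)OO1
Why: Oxidation of a secondary alkyl boronate: peroxide adds to boron and C3 migrates from boron to oxygen with retention, so the 3-OH takes the β position held by boron (the descriptors change only through priorities). The mild, buffered perborate spares the aryl silyl ethers and disfavours β-elimination of the neighbouring alkoxy groups.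

Step 10
Reactants: 18 (2R,3S,4R)-4,5-dimethoxy-8-(3-methylbut-2-enyl)-7-(triisopropylsilyloxy)-2-[4-(triisopropylsilyloxy)phenyl]chroman-3-ol
Product: 19 tert-butyl (2R,3S,4R)-4,5-dimethoxy-8-(3-methylbut-2-enyl)-7-(triisopropylsilyloxy)-2-[4-(triisopropylsilyloxy)phenyl]chroman-3-yl carbonate
Conditions: Boc2O (2 equiv), DMAP (0.2 equiv), CH2Cl2, rt
Reagents that add atoms: di-tert-butyl dicarbonate (Boc2O), CC(C)(C)OC(=O)OC(=O)OC(C)(C)C
Why: DMAP-catalysed acylation of the only free hydroxyl to its tert-butyl carbonate, which is both the protecting group and the internal oxygen nucleophile for C4.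

Step 11
Reactants: 19 tert-butyl (2R,3S,4R)-4,5-dimethoxy-8-(3-methylbut-2-enyl)-7-(triisopropylsilyloxy)-2-[4-(triisopropylsilyloxy)phenyl]chroman-3-yl carbonate
Product: 21 3,4-cis cyclic carbonate of (2R,3S,4S)-5-methoxy-8-(3-methylbut-2-enyl)-7-(triisopropylsilyloxy)-2-[4-(triisopropylsilyloxy)phenyl]chroman-3,4-diol (2α-aryl; 3β,4β-dioxygen), via dioxolanylium ion 20 (not isolated)
Conditions: BF3·OEt2 (0.3 equiv), 4 Å MS, CH2Cl2, −78 to −40 °C; Et3N quench
Reagents that add atoms: none
Why: Lewis acid ionisation of the benzylic methyl ether, stabilised by the ortho and para oxygens of ring A (an SN1 substitution at C4 of the kind used with 4-alkoxyflavans), then neighbouring-group capture by the carbonyl oxygen of the tert-butyl carbonate and loss of 2-methylpropene from ion 20. A five-membered carbonate on ring C can only be cis-fused, so the new C4–O bond is β, cis to C3–O, whichever C4 epimer of 19 enters.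

Step 12
Reactants: 21 3,4-cis cyclic carbonate of the bis-silyl diol
Product: 22 (2R,3S,4S)-5-methoxy-8-(3-methylbut-2-enyl)-7-(triisopropylsilyloxy)-2-[4-(triisopropylsilyloxy)phenyl]chroman-3,4-diol
Conditions: K2CO3 (0.3 equiv), MeOH/THF (1:1), 0 °C
Reagents that add atoms: none
Why: Base-catalysed transesterification of the strained five-membered carbonate to the diol and dimethyl carbonate, with both ring C–O bonds untouched. It is done before the phenols are freed, so that no 7-phenoxide is present while C4 still carries a leaving group.

Step 13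
Reactants: 22 (2R,3S,4S)-5-methoxy-8-(3-methylbut-2-enyl)-7-(triisopropylsilyloxy)-2-[4-(triisopropylsilyloxy)phenyl]chroman-3,4-diol
Product: 23 5-O-methyl-8-prenylafzelechin-4β-ol, (2R,3S,4S)-2-(4-hydroxyphenyl)-5-methoxy-8-(3-methylbut-2-enyl)chroman-3,4,7-triol
Conditions: Bu4NF (2.5 equiv), AcOH (2.5 equiv), THF, 0 °C; pH 7 buffer work-up
Reagents that add atoms: none
Why: Fluoride cleavage of the two aryl silyl ethers. Acetic acid buffers the phenoxides so that neither quinone methide formation at C4 nor ring opening at C2 is provoked, and no acid strong enough to ionise the C4–OH is present.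

## Compound list

1 | 5-methoxyresorcinol (5-methoxybenzene-1,3-diol) | COc1cc(O)cc(O)c1 | starting material
2 | 1-methoxy-3,5-bis(methoxymethoxy)benzene | COCOc1cc(OC)cc(OCOC)c1 | intermediate
3 | 1-bromo-3-methylbut-2-ene (prenyl bromide) | CC(C)=CCBr | starting material
4 | [4-methoxy-2,6-bis(methoxymethoxy)phenyl]lithium | [Li]c1c(OCOC)cc(OC)cc1OCOC | intermediate (not isolated)
5 | 5-methoxy-1,3-bis(methoxymethoxy)-2-(3-methylbut-2-enyl)benzene | COCOc1cc(OC)cc(OCOC)c1CC=C(C)C | intermediate
6 | [6-methoxy-2,4-bis(methoxymethoxy)-3-(3-methylbut-2-enyl)phenyl]lithium | COCOc1cc(OC)c([Li])c(OCOC)c1CC=C(C)C | intermediate (not isolated)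
7 | 6-methoxy-2,4-bis(methoxymethoxy)-3-(3-methylbut-2-enyl)benzaldehyde | COCOc1cc(OC)c(C=O)c(OCOC)c1CC=C(C)C | intermediate
8 | 2,4-dihydroxy-6-methoxy-3-(3-methylbut-2-enyl)benzaldehyde | COc1cc(O)c(CC=C(C)C)c(O)c1C=O | intermediate
9 | 2-hydroxy-6-methoxy-3-(3-methylbut-2-enyl)-4-(triisopropylsilyloxy)benzaldehyde | COc1cc(O[Si](C(C)C)(C(C)C)C(C)C)c(CC=C(C)C)c(O)c1C=O | intermediate
10 | 4-ethynylphenol | C#Cc1ccc(O)cc1 | starting material
11 | (4-ethynylphenoxy)triisopropylsilane | C#Cc1ccc(O[Si](C(C)C)(C(C)C)C(C)C)cc1 | intermediate
12 | pinacolborane (4,4,5,5-tetramethyl-1,3,2-dioxaborolane) | CC1(C)OBOC1(C)C | starting material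
13 | (E)-2-[4-(triisopropylsilyloxy)styryl]-4,4,5,5-tetramethyl-1,3,2-dioxaborolane | CC1(C)OB(/C=C/c2ccc(O[Si](C(C)C)(C(C)C)C(C)C)cc2)OC1(C)C | intermediate
14 | trimethyl orthoformate | COC(OC)OC | starting material
15 | 2-(dimethoxymethyl)-3-methoxy-6-(3-methylbut-2-enyl)-5-(triisopropylsilyloxy)phenol | COc1cc(O[Si](C(C)C)(C(C)C)C(C)C)c(CC=C(C)C)c(O)c1C(OC)OC | intermediate (not isolated)
16 | [2-hydroxy-6-methoxy-3-(3-methylbut-2-enyl)-4-(triisopropylsilyloxy)benzylidene](methyl)oxonium, ion-paired with the chiral phosphate (protonated 4-methoxy ortho-quinone methide) | COc1cc(O[Si](C(C)C)(C(C)C)C(C)C)c(CC=C(C)C)c(O)c1C=[O+]C | intermediate (not isolated)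
17 | (2S,3S,4S)-4,5-dimethoxy-8-(3-methylbut-2-enyl)-3-(4,4,5,5-tetramethyl-1,3,2-dioxaborolan-2-yl)-7-(triisopropylsilyloxy)-2-[4-(triisopropylsilyloxy)phenyl]chroman | COc1cc(O[Si](C(C)C)(C(C)C)C(C)C)c(CC=C(C)C)c2c1[C@@H](OC)[C@H](B1OC(C)(C)C(C)(C)O1)[C@@H](c1ccc(O[Si](C(C)C)(C(C)C)C(C)C)cc1)O2 | intermediate
18 | (2R,3S,4R)-4,5-dimethoxy-8-(3-methylbut-2-enyl)-7-(triisopropylsilyloxy)-2-[4-(triisopropylsilyloxy)phenyl]chroman-3-ol | COc1cc(O[Si](C(C)C)(C(C)C)C(C)C)c(CC=C(C)C)c2c1[C@@H](OC)[C@H](O)[C@@H](c1ccc(O[Si](C(C)C)(C(C)C)C(C)C)cc1)O2 | intermediate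
19 | tert-butyl (2R,3S,4R)-4,5-dimethoxy-8-(3-methylbut-2-enyl)-7-(triisopropylsilyloxy)-2-[4-(triisopropylsilyloxy)phenyl]chroman-3-yl carbonate | COc1cc(O[Si](C(C)C)(C(C)C)C(C)C)c(CC=C(C)C)c2c1[C@@H](OC)[C@H](OC(=O)OC(C)(C)C)[C@@H](c1ccc(O[Si](C(C)C)(C(C)C)C(C)C)cc1)O2 | intermediate
20 | cis-fused 2-tert-butoxy-1,3-dioxolan-2-ylium ion spanning C3 and C4 of the bis-silyl flavan | COc1cc(O[Si](C(C)C)(C(C)C)C(C)C)c(CC=C(C)C)c2c1[C@@H]3O[C+](OC(C)(C)C)O[C@@H]3[C@@H](c1ccc(O[Si](C(C)C)(C(C)C)C(C)C)cc1)O2 | intermediate (not isolated)
21 | 3,4-cis cyclic carbonate of (2R,3S,4S)-5-methoxy-8-(3-methylbut-2-enyl)-7-(triisopropylsilyloxy)-2-[4-(triisopropylsilyloxy)phenyl]chroman-3,4-diol | COc1cc(O[Si](C(C)C)(C(C)C)C(C)C)c(CC=C(C)C)c2c1[C@@H]3OC(=O)O[C@@H]3[C@@H](c1ccc(O[Si](C(C)C)(C(C)C)C(C)C)cc1)O2 | intermediate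
22 | (2R,3S,4S)-5-methoxy-8-(3-methylbut-2-enyl)-7-(triisopropylsilyloxy)-2-[4-(triisopropylsilyloxy)phenyl]chroman-3,4-diol | COc1cc(O[Si](C(C)C)(C(C)C)C(C)C)c(CC=C(C)C)c2c1[C@H](O)[C@H](O)[C@@H](c1ccc(O[Si](C(C)C)(C(C)C)C(C)C)cc1)O2 | intermediate
23 | 5-O-methyl-8-prenylafzelechin-4β-ol, (2R,3S,4S)-2-(4-hydroxyphenyl)-5-methoxy-8-(3-methylbut-2-enyl)chroman-3,4,7-triol | COc1cc(O)c(CC=C(C)C)c2c1[C@H](O)[C@H](O)[C@@H](c1ccc(O)cc1)O2 | target

## Step count and least certain steps

Total step count: 13. Longest linear sequence: 11 steps (steps 1–5 and 8–13 from 1); the boronate arm is 2 steps (6 and 7) before the union.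

**Step 8 (key step, proposed new method).** The most likely failure is loss of boron. This can happen by transfer of the styrenyl group to C4 with departure of boron from the β-boryl cation before the phenol oxygen closes the ring, or by re-ionisation of the product at C4 followed by elimination of boron and methoxide across C3–C4. Further risks are:
- slow addition, because ion 16 is strongly stabilised and the boryl group lowers the nucleophilicity of the styrene;
- addition of the prenyl alkene of a second molecule;
- methylation of the catalyst by the orthoformate;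
- poor facial selectivity.

Fallback with known chemistry (chalcone epoxide route), setting out from 5 and returning at 18:
- Lithiation of 5 as in step 3 and acylation with N-methoxy-N-methylacetamide should give 1-[6-methoxy-2,4-bis(methoxymethoxy)-3-(3-methylbut-2-enyl)phenyl]ethanone F1.
- Claisen–Schmidt condensation with 4-(methoxymethoxy)benzaldehyde (KOH, EtOH) should give the E chalcone F2.
- Juliá–Colonna epoxidation (poly-L-leucine, urea–H2O2, DBU, THF), a nucleophilic epoxidation that leaves the prenyl alkene alone, should give the (2R,3S)-epoxy ketone F3.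
- Methanolic HCl removes the three MOM groups, and the freed 2'-phenol opens the epoxide at the benzylic carbon with inversion to give (2R,3R)-5-O-methyl-8-prenylaromadendrin F4.
- TIPSCl and imidazole silylate the two phenols to the bis-silyl dihydroflavonol F5.
- NaBH4 reduces the ketone to the 3,4-trans diol F6.
- PPTS in methanol exchanges the benzylic 4-OH for methoxy to give 18, together with its C4 epimer 4-epi-18 F7. Both converge at 21 in step 11.

**Step 11 (C4 inversion through the carbonate).** The likely failures are capture of the C4 cation by the nucleophilic C6 position of a second molecule, alkylation of ring A or the prenyl alkene by the tert-butyl cation, proton loss from C3, and cleavage of the carbonate by the Lewis acid before ionisation.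

Fallback (oxidation and reduction at C4 instead of cation capture), setting out from 18 and returning at 23:
- TBSOTf and 2,6-lutidine give the 3-O-tert-butyldimethylsilyl ether F8.
- PPTS in wet acetone hydrolyses the 4-methoxy group to the flavan-4-ol F9 (either epimer).
- Dess–Martin periodinane gives the flavan-4-one F10.
- LiBH(s-Bu)3 in THF at −78 °C, approaching anti to the 3-silyloxy group, should give the 3,4-cis alcohol F11.
- Bu4NF/AcOH removes the three silyl groups to give 23.

**Step 3 (formylation).** The likely failure is competing deprotonation at the benzylic and allylic CH2 of the prenyl group, which is flanked by two chelating MOM ethers, instead of ring metalation.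

Fallback (electrophilic ortho-formylation of the free phenol instead of metalation), setting out from 5 and returning at 8:
- Methanolic HCl removes the MOM groups to give 5-methoxy-2-(3-methylbut-2-enyl)benzene-1,3-diol F12.
- Magnesium-mediated ortho-formylation (MgCl2, Et3N, paraformaldehyde, MeCN, reflux) places the aldehyde at one of the two equivalent positions ortho to a hydroxyl, giving 8.

**Step 12 (carbonate opening).** The likely failure is premature loss of the 7-O-silyl group under methoxide. The 7-phenoxide could then expel the C4 carbonate oxygen, and methanol would add back with loss of the C4 configuration.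

Fallback (hydride reduction instead of alkoxide transesterification), setting out from 21 and returning at 22: reductive opening of the carbonate with i-Bu2AlH in CH2Cl2 at −78 °C, which reduces the carbonyl carbon to methanol and generates no alkoxide able to attack silicon. This fallback makes no new compound (F0).

## Further compounds

F1 | step 8 | 1-[6-methoxy-2,4-bis(methoxymethoxy)-3-(3-methylbut-2-enyl)phenyl]ethanone | COCOc1cc(OC)c(C(C)=O)c(OCOC)c1CC=C(C)C
F2 | step 8 | (E)-1-[6-methoxy-2,4-bis(methoxymethoxy)-3-(3-methylbut-2-enyl)phenyl]-3-[4-(methoxymethoxy)phenyl]prop-2-en-1-one | COCOc1ccc(/C=C/C(=O)c2c(OC)cc(OCOC)c(CC=C(C)C)c2OCOC)cc1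
F3 | step 8 | [(2R,3S)-3-[4-(methoxymethoxy)phenyl]oxiran-2-yl][6-methoxy-2,4-bis(methoxymethoxy)-3-(3-methylbut-2-enyl)phenyl]methanone | O=C(c1c(OC)cc(OCOC)c(CC=C(C)C)c1OCOC)[C@@H]1O[C@H]1c1ccc(OCOC)cc1
F4 | step 8 | (2R,3R)-3,7-dihydroxy-2-(4-hydroxyphenyl)-5-methoxy-8-(3-methylbut-2-enyl)chroman-4-one (5-O-methyl-8-prenylaromadendrin) | COc1cc(O)c(CC=C(C)C)c2c1C(=O)[C@H](O)[C@@H](c1ccc(O)cc1)O2
F5 | step 8 | (2R,3R)-3-hydroxy-5-methoxy-8-(3-methylbut-2-enyl)-7-(triisopropylsilyloxy)-2-[4-(triisopropylsilyloxy)phenyl]chroman-4-one | COc1cc(O[Si](C(C)C)(C(C)C)C(C)C)c(CC=C(C)C)c2c1C(=O)[C@H](O)[C@@H](c1ccc(O[Si](C(C)C)(C(C)C)C(C)C)cc1)O2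
F6 | step 8 | (2R,3S,4R)-5-methoxy-8-(3-methylbut-2-enyl)-7-(triisopropylsilyloxy)-2-[4-(triisopropylsilyloxy)phenyl]chroman-3,4-diol | COc1cc(O[Si](C(C)C)(C(C)C)C(C)C)c(CC=C(C)C)c2c1[C@@H](O)[C@H](O)[C@@H](c1ccc(O[Si](C(C)C)(C(C)C)C(C)C)cc1)O2
F7 | step 8 | (2R,3S,4S)-4,5-dimethoxy-8-(3-methylbut-2-enyl)-7-(triisopropylsilyloxy)-2-[4-(triisopropylsilyloxy)phenyl]chroman-3-ol (4-epi-18) | COc1cc(O[Si](C(C)C)(C(C)C)C(C)C)c(CC=C(C)C)c2c1[C@H](OC)[C@H](O)[C@@H](c1ccc(O[Si](C(C)C)(C(C)C)C(C)C)cc1)O2
F8 | step 11 | (2R,3S,4R)-3-(tert-butyldimethylsilyloxy)-4,5-dimethoxy-8-(3-methylbut-2-enyl)-7-(triisopropylsilyloxy)-2-[4-(triisopropylsilyloxy)phenyl]chroman | COc1cc(O[Si](C(C)C)(C(C)C)C(C)C)c(CC=C(C)C)c2c1[C@@H](OC)[C@H](O[Si](C)(C)C(C)(C)C)[C@@H](c1ccc(O[Si](C(C)C)(C(C)C)C(C)C)cc1)O2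
F9 | step 11 | (2R,3S,4RS)-3-(tert-butyldimethylsilyloxy)-5-methoxy-8-(3-methylbut-2-enyl)-7-(triisopropylsilyloxy)-2-[4-(triisopropylsilyloxy)phenyl]chroman-4-ol | COc1cc(O[Si](C(C)C)(C(C)C)C(C)C)c(CC=C(C)C)c2c1C(O)[C@H](O[Si](C)(C)C(C)(C)C)[C@@H](c1ccc(O[Si](C(C)C)(C(C)C)C(C)C)cc1)O2
F10 | step 11 | (2R,3R)-3-(tert-butyldimethylsilyloxy)-5-methoxy-8-(3-methylbut-2-enyl)-7-(triisopropylsilyloxy)-2-[4-(triisopropylsilyloxy)phenyl]chroman-4-one | COc1cc(O[Si](C(C)C)(C(C)C)C(C)C)c(CC=C(C)C)c2c1C(=O)[C@H](O[Si](C)(C)C(C)(C)C)[C@@H](c1ccc(O[Si](C(C)C)(C(C)C)C(C)C)cc1)O2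
F11 | step 11 | (2R,3S,4S)-3-(tert-butyldimethylsilyloxy)-5-methoxy-8-(3-methylbut-2-enyl)-7-(triisopropylsilyloxy)-2-[4-(triisopropylsilyloxy)phenyl]chroman-4-ol | COc1cc(O[Si](C(C)C)(C(C)C)C(C)C)c(CC=C(C)C)c2c1[C@H](O)[C@H](O[Si](C)(C)C(C)(C)C)[C@@H](c1ccc(O[Si](C(C)C)(C(C)C)C(C)C)cc1)O2
F12 | step 3 | 5-methoxy-2-(3-methylbut-2-enyl)benzene-1,3-diol | COc1cc(O)c(CC=C(C)C)c(O)c1
F0 | step 12 | none | none
A1 | alternative 1 | [2-hydroxy-6-methoxy-4-(methoxymethoxy)-3-(3-methylbut-2-enyl)phenyl] [(4R,5S)-5-[4-(methoxymethoxy)phenyl]-2,2-dimethyl-1,3-dioxolan-4-yl] ketone | COc1cc(OCOC)c(CC=C(C)C)c(O)c1C(=O)[C@@H]1OC(C)(C)O[C@H]1c1ccc(OCOC)cc1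
A2 | alternative 1 | 3-methoxy-5-(methoxymethoxy)-6-(3-methylbut-2-enyl)-2-(trimethylsilyl)phenyl trifluoromethanesulfonate | COc1cc(OCOC)c(CC=C(C)C)c(OS(=O)(=O)C(F)(F)F)c1[Si](C)(C)C
A3 | alternative 1 | (4R,5S)-5-[4-(methoxymethoxy)phenyl]-2,2-dimethyl-1,3-dioxolane-4-carboxylic acid | OC(=O)[C@@H]1OC(C)(C)O[C@H]1c1ccc(OCOC)cc1
A4 | alternative 2 | 3,4-cis cyclic carbonate of 8-bromo-7,4'-bis-O-tert-butyldimethylsilyl-5-O-methylafzelechin-4β-ol | COc1cc(O[Si](C)(C)C(C)(C)C)c(Br)c2c1[C@@H]3OC(=O)O[C@@H]3[C@@H](c1ccc(O[Si](C)(C)C(C)(C)C)cc1)O2
A5 | alternative 2 | tert-butyl carbonate of 8-bromo-7,4'-bis-O-tert-butyldimethylsilyl-5-O-methylafzelechin (3-O-Boc; 2R,3S) | COc1cc(O[Si](C)(C)C(C)(C)C)c(Br)c2c1C[C@H](OC(=O)OC(C)(C)C)[C@@H](c1ccc(O[Si](C)(C)C(C)(C)C)cc1)O2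
A6 | alternative 3 | (2R,3R)-3,4'-bis-O-tert-butyldimethylsilyl-5-O-methyl-8-prenylaromadendrin | COc1cc(O)c(CC=C(C)C)c2c1C(=O)[C@H](O[Si](C)(C)C(C)(C)C)[C@@H](c1ccc(O[Si](C)(C)C(C)(C)C)cc1)O2
A7 | alternative 3 | (2R,3R)-3-(tert-butyldimethylsilyloxy)-2-[4-(tert-butyldimethylsilyloxy)phenyl]-5-(phenylsulfinyl)-2,3-dihydro-4H-pyran-4-one | O=C1C(S(=O)c2ccccc2)=CO[C@H](c2ccc(O[Si](C)(C)C(C)(C)C)cc2)[C@H]1O[Si](C)(C)C(C)(C)C
A8 | alternative 3 | 1,1-dimethoxy-7-methyl-3-(trimethylsilyloxy)octa-1,3,6-triene | COC(OC)=CC(O[Si](C)(C)C)=CCC=C(C)C
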